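The runs come from a simulation on assumed constants; the scatter is artificial.

The closed, stirred vessel held a racemic substrate, a single-handed free catalyst, a solid reagent dissolving as it went, and a racemization catalyst able to exchange the two substrates.

| setting | larch | cedar | flask |
|---|---|---|---|
| left-handed substrate | 0.15 M | 0.60 M | 0.30 M |
| right-handed substrate | 0.15 M | 0.60 M | 0.30 M |
| solid reagent | 0.90 M | 0.90 M | 0.900 M |
| free catalyst | 1.5 mM | 1.5 mM | 1.5 mM |
| racemization catalyst | 6 mM | 6 mM | 6.0 mM |
| added ligand | 6 mM | 6 mM | 6.0 mM |
| remark | run made earlier | run made earlier |  |
| time |  |  | 1.5 h |

- larch (time / min: left-handed product / %, right-handed product / %): 8.00: 6.6, 0; 12.0: 9.5, 2.3; 20.0: 13.6, 6.2; 30.0: 23.2, 10.9; 50.0: 35.1, 17.8; 90.0: 47.6, 30.8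
- cedar (time / min: left-handed product / %, right-handed product / %): 8.00: 1.5, 2.5; 12.0: 6.7, 2.4; 20.0: 11.7, 4.8; 30.0: 17.5, 9.0; 50.0: 28.2, 14.7; 90.0: 42.4, 25.9

(readings scatter by 1 percentage point)

- free catalyst is single-handed; left-handed substrate and right-handed substrate are mirror images of each other, charged as a racemate, each of them at the stated concentration
- as a solid, counted per litre of solution: solid reagent
- the earlier runs were read with a standard deviation of 1 percentage point
- at the start none of the solid reagent is in solution
- an excess is below zero if the other one leads

1. left-handed product and right-handed product together, in percent of the left-handed substrate and right-handed substrate charged together, at 1.5 h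
2. excess of left-handed product over right-handed product in the product at 1.5 h
3. whether the exchange between left-handed substrate and right-handed substrate keeps pace with the reaction: how far the product's excess at 1.5 h gets from its value without exchange to its value with instant exchange (above 80% keeps pace, below 20% hardly takes part, else lags behind)

At the bench I first divided left-handed by right-handed product and called that the selectivity factor. In larch this gave 2.13 at 30.0 min but 1.55 at 90.0 min. One ratio marked the border of the rule: by 30.0 min in larch the left-handed product already read 46.4% of the left-handed charge, so the substrates in larch were no longer at their charged levels.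

I therefore replaced the varying pace by its mean over the run. If each substrate falls at a rate proportional to its own level, with the same varying factor for both, the logarithm of its fraction remaining is its rate constant times the mean of that factor times the time, however the factor varies. My remainder ratio, ln(left-handed fraction remaining) / ln(right-handed fraction remaining), then equals the selectivity factor without exchange and goes to 1 with instant exchange. At 50.0 min the readings gave 2.75 in larch and 2.38 in cedar, so I carried their mean as my remainder ratio, 2.57. Cedar still read 2.58 at 90.0 min, so I judged that exchange hardly takes part.

The flask's charge was twice larch's and half cedar's, so for the flask I took the mean right-handed fraction remaining of the two runs at 90.0 min, 43.3%. Raised to my ratio, this gave my estimate of 11.7% of the left-handed substrate remaining in the flask, and so an estimated yield of 72.5% and an estimated excess of 21.8%. The forecast said 74%, 22.5% and lags behind, holding that “Larch and cedar both retain about 30% of that gap”, and so parted from me on the pace.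

The flask gave 74.1% and 20.8%, and the exchange was rated hardly takes part, its excess getting 6.8% of the way from the value without exchange to the value with instant exchange. The flask's remainder ratio was 2.21. In the flask after 0.150 h the racemization catalyst stood at 15.4% of its charge, and at 1.50 h the relaxation half-life of the two substrates by the exchange alone, both ways together, was 10.8 h, longer at that moment than the run of 1.5 h.

    2 racemization catalyst → spent catalyst (k = 51.0 M⁻¹ min⁻¹)
    partner + free catalyst + right-handed substrate → free catalyst + right-handed product (k = 51.0 M⁻² min⁻¹)
    solid reagent ⇌ partner, rate k3*(cs3 - [partner]) while solid is left; crystals form when [partner] > cs3 (solubility = 0.260 M, k = 0.120 min⁻¹)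
    left-handed substrate + racemization catalyst ⇌ right-handed substrate + racemization catalyst, rate k4*[racemization catalyst]*[left-handed substrate] forward; the back reaction follows from the equilibrium constant (k = 5.00 M⁻¹ min⁻¹)
    partner + free catalyst + left-handed substrate → free catalyst + left-handed product (k = 120 M⁻² min⁻¹)
    free catalyst + added ligand ⇌ idle complex (K = 91.0 M⁻¹, k = 530 M⁻¹ min⁻¹)

The neighbouring flask with a quarter of the free catalyst kept 77.1% of its right-handed substrate. My ratio then put its left-handed fraction remaining at 51.3% and its excess at 36.1%; the computed excess was 34.0%.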